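## The problem

The target is a 14-membered carbocycle (C1–C14, cembrane numbering) that carries three features at once: a cis-fused α-methylene-γ-butyrolactone across C1–C2, a 1,2-dioxane that bridges C8 and C11 through C9–C10, and two E-trisubstituted olefins (C3=C4 and C12=C13). It has five stereocentres (1S, 2S, 7S, 8R, 11S). C8 and C11 are tied together by the peroxide and C7 is next to C8, but C1 and C2 are separated from this group by the two olefins, so nothing relays stereochemistry from the dioxane to the lactone except the conformation of the large ring or a reagent. C8 is quaternary (methyl, peroxide oxygen, C7, C9) and cannot be corrected once formed, so it has to come from a stereospecific C–O bond formation. Its neighbour C7 gets only a weak bias from it (methyl against ring CH2) and needs reagent control. The O–O bond will not survive low-valent metals, phosphines at elevated temperature, LiAlH4 or hard carbanions, and the hydrogen at C11 invites base-induced Kornblum–DeLaMare cleavage whenever C12 is a carbonyl carbon. The α-methylene lactone is a Michael acceptor, the allylic C2–O and C11–O bonds can ionise under strong acid, and the C7 acetate excludes hydride reagents once it is in place. The feature that opens the structure is the dioxane itself: C7 on C8 and C12 on C11 lie on the same face of the ring, so a bond drawn between C7 and C12 turns the dioxane into the peroxide bridge of a 2,3-dioxabicyclo[2.2.2]octane. That bicycle is the [4+2] adduct of O2 with a 1-methylcyclohexa-1,3-diene whose remaining two carbons (C7, C12) are a cis-diol, which is an arene cis-dihydrodiol. The price is that the peroxide is present from the fourth step on and every later reagent has to respect it.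

## Retrosynthesis

**C1–C2 and the lactone C–O bond (29 ⇒ 27).** The last cut removes the ring-fusion bond and the lactone together, leaving the open-chain enal 27 with a 2-(methoxycarbonyl)allylboronate at the other end. The neighbouring ring bonds are poorer places to close: the trisubstituted olefins would give E/Z mixtures by metathesis, and the classical closure of cembranolides at this very bond uses divalent chromium or zinc, which would reduce the O–O bond. An allylboration is neutral, and its closed chair transition state converts the olefin geometry of the boronate (C14 cis to CH2B) into the cis ring fusion. The precursor has no C1/C2 stereocentres, no lactone and no large ring. The forward step must run at high dilution with mild acceleration and must select one face of the aldehyde, for which a chiral phosphoric acid is used.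

**C1=C15 (27 ⇒ 24 + 26).** The boronate is attached by cross-metathesis of the terminal olefin of 24 with the boryl acrylate 26, made in one step from methyl 2-(bromomethyl)acrylate 25. The carbonyl route to such boronates (Baylis–Hillman adduct, then borylation) would need a β,γ-unsaturated aldehyde at C1 that conjugates easily. Metathesis is neutral, peroxide-tolerant and gives the thermodynamic E enoate, which is the geometry the ring closure needs.

**C14–C1 and the C2 oxidation level (24 ⇒ 23 ⇒ 22 ⇒ 21).** Enal 24 comes from allylic alcohol 23 (MnO2) and this from silyl ether 22. The vinyl group of 22 (C1 and the carbon lost as ethene) is joined to C14 by Stille coupling of the allylic acetate in diacetate 21. The same acetylation puts the final acetate on C7 and the leaving group on C14, so C7 needs no protecting group at any stage.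

**C12=C13 (21 ⇒ 20 ⇒ 19 ⇒ 18).** Diacetate 21 comes from diol 20, the reduction product of enoate 19, which is the Wittig product of methyl ketone 18 with a stabilised ylide. A non-stabilised ylide would be basic enough to trigger Kornblum–DeLaMare cleavage at C11 and is known to favour the wrong (Z) olefin with α-oxygenated ketones. The stabilised ylide is nearly neutral and places the ester trans to the dioxane, which is the E geometry required.

**C6–C7 (18 ⇒ 10 + 16).** The C2–C6 chain with the E-C3=C4 olefin already in place is added as a dialkylzinc (17, from iodide 16) to the aldehyde of keto aldehyde 10 under titanium/bis-sulfonamide catalysis. This reagent is aldehyde-selective, non-basic and sets C7 by catalyst control. Iodide 16 comes in four steps from but-3-yn-1-ol 11 by carboalumination, which fixes the olefin geometry.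

**C12–CH3 and the temporary bond C7–C12 (10 ⇒ 9 ⇒ 8 ⇒ 7).** Keto aldehyde 10 is the oxidation product of 9, formed by chemoselective methyl addition to the less hindered aldehyde of dialdehyde 8. Dialdehyde 8 is the glycol-cleavage product of the bicyclic diol 7. The two aldehydes differ in that C7 sits on the quaternary C8 and C12 on the tertiary C11, and this difference carries the differentiation.

**The two C–O bonds of the dioxane (7 ⇒ 6 ⇒ 5 ⇒ 4).** Diol 7 comes from acetonide 6, the diimide reduction product of endoperoxide 5, and 5 is the singlet-oxygen adduct of diene acetonide 4. This cut removes one ring, two skeletal bonds and both peroxide stereocentres in a single well-precedented cycloaddition on a nine-carbon compound. No other way of forming the dioxane sets the quaternary C8 and C11 together with such certainty.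

**Chiral pool (4 ⇒ 3 ⇒ 2 ⇒ 1).** Acetonide 4 is made from (1R,2S)-3-methylcyclohexa-3,5-diene-1,2-diol 3. This is the enantiomer of the diol that toluene dioxygenase makes from toluene; it is reached from 4-iodotoluene 1 by dihydroxylation next to iodine (2) and hydrogenolysis of the C–I bond.

## Roads not taken

**Alternative 1:** The carbocycle would be made from a 12-membered lactone. After methylenation of the lactone carbonyl, the allyl vinyl ether held in the ring rearranges on heating: C5–C6 forms, O–C3 breaks, and the 14-membered ketone A1 results, with a C7 ketone, a C8 exocyclic methylene group and E-C3=C4. Its merits are real. Macrolactonisation is the most dependable entry to a large ring, the rearrangement is stereospecific for the C3=C4 geometry, and no peroxide is present, so strong bases and hydrides can be used freely. In these respects it is better than the chosen plan. Its weakness lies after A1: the dioxane must be built from the 1,1-disubstituted olefin at C8 and the oxygen at C11. That means a radical hydroperoxidation at the tertiary C8 without facial control followed by a displacement at C11, so the hardest centre of the molecule is set by the least controlled step. The C7 ketone must then be reduced next to it, and the lactone is still two oxidation levels away. The chosen plan sets against this a cycloaddition that fixes C8 and C11 together at the start, and pays with about nineteen steps run in the presence of an O–O bond.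

**Alternative 2:** The ring would be closed at C9=C10, inside the future dioxane. The second-generation Grubbs catalyst RuCl2(H2IMes)(PCy3)(=CHPh) joins the vinyl group on the C7–C8 epoxide to the vinyl group on the C11 carbinol and gives A2, with the lactone and both trisubstituted olefins already complete. Metathesis between two monosubstituted vinyl groups is the best-precedented macrocyclisation available here and is more certain than the ring closure of the chosen plan. C7 and C8 would come from a reagent-controlled epoxidation, and the route would be shorter. The difficulty is moved to the end: the C11 alcohol has to become a hydroperoxide and then open the epoxide at the tertiary allylic C8. Substitution at a secondary allylic carbinol by H2O2 competes with SN2′ and elimination, the α-methylene lactone is itself a target for nucleophilic peroxide (Weitz–Scheffer epoxidation), acid-promoted opening at C8 can pass through the allyl cation and lose the configuration, and only the Z olefin can close the dioxane. The C9=C10 bond must finally be reduced by diimide in the presence of an exocyclic enoate that diimide reduces faster. The chosen plan is longer and has the weaker ring closure, but its only peroxide-forming event is a known reaction on a simple diene.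

**Alternative 3:** The ring would be closed at C13–C14 by electrochemical decarboxylative alkenylation. At the cathode, with NiBr2 and 2,2′-bipyridine, an N-acyloxyphthalimide gives the C14 radical, which is captured by the alkenylnickel from a C13 iodide to give A3, with a saturated cis-lactone, the 7,8-epoxide and a silylated C11 alcohol. Two things are better than in the chosen plan: the E-C12=C13 olefin comes from a vinyl iodide of fixed geometry instead of an olefination of a base-sensitive ketone, and C1/C2 are set in a small lactone by ordinary chemistry and do not depend on the ring closure. The weak points are the ring closure itself (a primary radical at high dilution can be reduced or can dimerise, and this coupling has little precedent for large rings) and the three late operations that A3 still needs: α-methylenation of the lactone through its enolate, conversion of the C11 silyl ether into a hydroperoxide that must open the epoxide at C8 as in Alternative 2, and acetylation. The chosen plan gives up the secure C1/C2 centres of A3 and has to win them back with a chiral acid in the ring closure; in exchange the dioxane, with its two stereocentres, is settled once and early.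

Key step: step 4

Remark: atoms carry cembrane numbers throughout; the configuration worked to is 1S,2S,7S,8R,11S with a cis-fused lactone and E olefins at C3 and C12, and the lactone fusion was confirmed as cis from the two ring-fusion descriptors.

Step 1
Reactants: 1 4-iodotoluene
Product: 2 (1S,2S)-3-iodo-6-methylcyclohexa-3,5-diene-1,2-diol
Conditions: whole cells of Pseudomonas putida UV4 (toluene dioxygenase), glucose, phosphate buffer pH 7.2, air, 30 °C
Reagents that add atoms: dioxygen, O=O
Why: Enzymatic arene cis-dihydroxylation; of the two para substituents iodine is the dominant directing group, so the diol is placed next to C–I, and both stereocentres are set by the enzyme.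

Step 2
Reactants: 2 (1S,2S)-3-iodo-6-methylcyclohexa-3,5-diene-1,2-diol
Product: 3 (1R,2S)-3-methylcyclohexa-3,5-diene-1,2-diol
Conditions: H2 (1 atm), Pd/C (5 %), NaOAc, MeOH, 0 °C, stopped after one equivalent of H2
Reagents that add atoms: none
Why: Catalytic hydrogenolysis of the vinyl C–I bond, which is cleaved faster than the diene is saturated and is the established way from iodo cis-dihydrodiols to the dioxygenase-inaccessible enantiomers; the stereocentres are untouched, only the numbering (and so the descriptors) changes.

Step 3
Reactants: 3 (1R,2S)-3-methylcyclohexa-3,5-diene-1,2-diol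
Product: 4 (3aS,7aR)-2,2,4-trimethyl-3a,7a-dihydro-1,3-benzodioxole (acetonide of 3)
Conditions: 2,2-dimethoxypropane, TsOH·H2O (cat.), acetone, 0 °C; used at once
Reagents that add atoms: 2,2-dimethoxypropane, COC(C)(C)OC
Why: Acid-catalysed transacetalisation of a cis-1,2-diol; the diene acetonide dimerises by Diels–Alder reaction on standing and is therefore taken directly into step 4.

Step 4
Reactants: 4 (3aS,7aR)-2,2,4-trimethyl-3a,7a-dihydro-1,3-benzodioxole
Product: 5 acetonide of (1R,4S,7R,8S)-1-methyl-2,3-dioxabicyclo[2.2.2]oct-5-ene-7,8-diol (diol oxygens anti to the O–O bridge; C1 and C4 are C8 and C11 of the target)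
Conditions: O2, visible light (sodium lamp), tetraphenylporphyrin (cat.), CH2Cl2, −30 °C
Reagents that add atoms: dioxygen (sensitised to singlet oxygen), O=O
Why: Singlet oxygen adds as a dienophile in a concerted suprafacial [4+2] cycloaddition across the diene termini C8 and C11, which the six-membered ring holds s-cis. The closest known reactions are the photooxygenations of acetonides of arene cis-dihydrodiols and of 1-substituted cyclohexa-1,3-dienes. The 1,2-dioxane ring is closed by the cycloaddition itself, both C–O bonds forming in one step to give the 2,3-dioxabicyclo[2.2.2]octene. C8 and C11 are set together: their cis relation follows from suprafacial addition, and their absolute configuration follows from approach anti to the dioxolane, whose oxygens and inward methyl group shield the other face. The two diol carbons that exert this control are the ones destroyed later by glycol cleavage. The step needs cycloaddition to outrun the ene reaction at the allylic hydrogens; the locked s-cis geometry secures this, since cyclic 1,3-dienes react with singlet oxygen predominantly by [4+2]. The low temperature keeps 4 from dimerising and 5 from rearranging to the bis-epoxide.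

Step 5
Reactants: 5 acetonide of (1R,4S,7R,8S)-1-methyl-2,3-dioxabicyclo[2.2.2]oct-5-ene-7,8-diol
Product: 6 acetonide of (1R,4S,7R,8S)-1-methyl-2,3-dioxabicyclo[2.2.2]octane-7,8-diol
Conditions: KO2CN=NCO2K, AcOH, MeOH/CH2Cl2, −20 °C to rt
Reagents that add atoms: none
Why: Diimide reduction; the concerted metal-free transfer of H2 saturates the strained bicyclic olefin and leaves the O–O bond intact, as is known for bicyclic endoperoxides.

Step 6
Reactants: 6 acetonide of (1R,4S,7R,8S)-1-methyl-2,3-dioxabicyclo[2.2.2]octane-7,8-diol
Product: 7 (1R,4S,7R,8S)-1-methyl-2,3-dioxabicyclo[2.2.2]octane-7,8-diol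
Conditions: CF3CO2H/H2O 9:1, 0 °C to rt
Reagents that add atoms: none
Why: Acid hydrolysis of the acetal; the saturated endoperoxide tolerates acid because its tertiary C–O bond is at a bridgehead and cannot ionise.

Step 7
Reactants: 7 (1R,4S,7R,8S)-1-methyl-2,3-dioxabicyclo[2.2.2]octane-7,8-diol
Product: 8 (3R,6S)-3-methyl-1,2-dioxane-3,6-dicarbaldehyde (cis; the C7 aldehyde on C8, the C12 aldehyde on C11)
Conditions: NaIO4 on silica gel, CH2Cl2, 0 °C; filtered and used at once
Reagents that add atoms: none
Why: Periodate glycol cleavage through the cyclic periodate ester of the cis-diol cuts the temporary C7–C12 bond; the supported reagent avoids water (hydrates) and base (epimerisation or Kornblum–DeLaMare cleavage at C11), and C8 and C11 are not touched.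

Step 8
Reactants: 8 (3R,6S)-3-methyl-1,2-dioxane-3,6-dicarbaldehyde
Product: 9 (3R,6S)-6-(1-hydroxyethyl)-3-methyl-1,2-dioxane-3-carbaldehyde (both epimers at the new carbinol C12)
Conditions: MeTi(OiPr)3 (1.05 equiv, from MeLi and ClTi(OiPr)3), THF, −78 to −40 °C; aq. NH4Cl
Reagents that add atoms: methyltitanium triisopropoxide, C[Ti](OC(C)C)(OC(C)C)OC(C)C
Why: Chemoselective organotitanium carbonyl addition; the reagent does not enolise aldehydes and discriminates strongly on steric grounds, so the C12 aldehyde on the tertiary C11 should react ahead of the C7 aldehyde on the quaternary C8. The new carbinol centre is removed in step 9, so its configuration does not matter.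

Step 9
Reactants: 9 (3R,6S)-6-(1-hydroxyethyl)-3-methyl-1,2-dioxane-3-carbaldehyde
Product: 10 (3R,6S)-6-acetyl-3-methyl-1,2-dioxane-3-carbaldehyde
Conditions: Dess–Martin periodinane, NaHCO3, CH2Cl2, 0 °C
Reagents that add atoms: none
Why: Dess–Martin oxidation of the secondary alcohol under buffered, non-basic conditions, which the aldehyde and the peroxide tolerate; the product is kept cold and used quickly because the C11 hydrogen is now α to a ketone.

Step 10
Reactants: 11 but-3-yn-1-ol
Product: 13 ethyl (E)-5-hydroxy-3-methylpent-2-enoate, via alkenylalane 12 (not isolated)
Conditions: Me3Al (3 equiv), Cp2ZrCl2 (0.25 equiv), CH2Cl2, 0 °C to rt; then ClCO2Et, 0 °C to rt; aq. HCl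
Reagents that add atoms: trimethylaluminium, C[Al](C)C; ethyl chloroformate, CCOC(=O)Cl
Why: Negishi zirconium-catalysed carboalumination adds methyl and aluminium syn across the alkyne with aluminium on the terminal carbon, and acylation of the C–Al bond with retention gives the E enoate (C2 trans to C5).

Step 11
Reactants: 13 ethyl (E)-5-hydroxy-3-methylpent-2-enoate
Product: 14 ethyl (E)-5-iodo-3-methylpent-2-enoate
Conditions: I2, PPh3, imidazole, CH2Cl2, 0 °C
Reagents that add atoms: iodine, II
Why: Appel-type iodination of a primary alcohol through the alkoxyphosphonium iodide; the olefin geometry is not involved.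

Step 12
Reactants: 14 ethyl (E)-5-iodo-3-methylpent-2-enoate
Product: 15 (E)-5-iodo-3-methylpent-2-en-1-ol
Conditions: iBu2AlH (2.2 equiv), CH2Cl2, −78 °C; aq. KNaC4H4O6
Reagents that add atoms: none
Why: 1,2-Reduction of an enoate to the allylic alcohol by iBu2AlH; the primary iodide is inert at −78 °C.

Step 13
Reactants: 15 (E)-5-iodo-3-methylpent-2-en-1-ol
Product: 16 tert-butyl{[(E)-5-iodo-3-methylpent-2-en-1-yl]oxy}dimethylsilane
Conditions: TBSCl, imidazole, DMF, rt
Reagents that add atoms: tert-butyldimethylsilyl chloride, CC(C)(C)[Si](C)(C)Cl
Why: Standard silylation; the silyl ether later distinguishes the C2 oxygen from the two hydroxyls that become acetates.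

Step 14
Reactants: 10 (3R,6S)-6-acetyl-3-methyl-1,2-dioxane-3-carbaldehyde; 16 tert-butyl{[(E)-5-iodo-3-methylpent-2-en-1-yl]oxy}dimethylsilane
Product: 18 keto alcohol: (8R,11S)-dioxane with acetyl on C11 and on C8 methyl plus the (7S)-CH(OH)CH2CH2C(CH3)=CHCH2OTBS chain (3E), via dialkylzinc 17 (not isolated)
Conditions: 16 (3 equiv), Et2Zn, CuI (cat.), 50 °C, then volatiles removed in vacuo; Ti(OiPr)4 (2 equiv), (1R,2R)-1,2-bis(trifluoromethanesulfonamido)cyclohexane (10 mol %), toluene, −20 °C, then 10
Reagents that add atoms: none
Why: Catalytic enantioselective addition of a functionalised dialkylzinc to an aldehyde under titanium bis-sulfonamide catalysis; the reagent is non-basic and leaves the ketone untouched. The (1R,2R)-ligand is the one that delivers alkyl groups to the Si face of aldehydes, which here gives 7S; catalyst control is relied on because the quaternary C8 offers only a weak bias.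

Step 15
Reactants: 18 keto alcohol (7S,8R,11S)
Product: 19 methyl (E)-enoate: as 18, with the acetyl group converted into (E)-C(CH3)=CH–CO2CH3 (C11 trans to the ester carbon C14)
Conditions: Ph3P=CHCO2Me (3 equiv), PhCO2H (10 mol %), toluene, 60 °C
Reagents that add atoms: methyl (triphenylphosphoranylidene)acetate, COC(=O)C=P(c1ccccc1)(c1ccccc1)c1ccccc1
Why: Wittig olefination of an α-oxygenated methyl ketone with a stabilised ylide; such ketones are activated and place the ester trans to the larger α-substituent, here the dioxane, which is the E geometry needed. The nearly neutral, acid-buffered ylide is chosen so that C11 is not deprotonated.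

Step 16
Reactants: 19 methyl (E)-enoate
Product: 20 diol: as 19, with CO2CH3 reduced to CH2OH (C14), the C7 hydroxyl free
Conditions: iBu2AlH (3.5 equiv), CH2Cl2, −78 °C; aq. KNaC4H4O6
Reagents that add atoms: none
Why: 1,2-Reduction of the enoate by iBu2AlH; dialkyl peroxides withstand this reagent at −78 °C, unlike LiAlH4, and the silyl ether is inert.

Step 17
Reactants: 20 diol
Product: 21 diacetate: C7–OAc (7S) and the primary allylic acetate at C14
Conditions: Ac2O, pyridine, DMAP (cat.), CH2Cl2, 0 °C to rt
Reagents that add atoms: acetic anhydride, CC(=O)OC(C)=O
Why: Acylation of both hydroxyls; the C7 acetate is the one in the target, and the C14 acetate is the leaving group for step 18.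

Step 18
Reactants: 21 diacetate
Product: 22 skipped diene: as 21, with CH2OAc at C14 replaced by CH2–CH=CH2 (C14, C1 and the carbon later lost as ethene), C12=C13 still E
Conditions: tributyl(vinyl)stannane, Pd(dba)2 (5 mol %), LiCl, DMF, rt
Reagents that add atoms: tributyl(vinyl)stannane, C=C[Sn](CCCC)(CCCC)CCCC
Why: Stille coupling of an allylic acetate with a vinylstannane under phosphine-free zerovalent palladium: ionisation to the π-allyl complex, transmetalation, and C–C bond formation at the less hindered terminus C14 with the E olefin retained. Only the allylic acetate ionises, and palladium-catalysed couplings are known to tolerate dialkyl peroxides.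

Step 19
Reactants: 22 skipped diene
Product: 23 allylic alcohol: as 22, with the C2 silyl ether cleaved to CH2OH
Conditions: HF·pyridine, pyridine, THF, 0 °C to rt
Reagents that add atoms: none
Why: Fluoride-mediated desilylation of a primary silyl ether under buffered conditions that leave the acetate and the peroxide alone.

Step 20
Reactants: 23 allylic alcohol
Product: 24 (E)-enal: as 23, with C2 oxidised to CHO
Conditions: MnO2 (activated), CH2Cl2, rt
Reagents that add atoms: none
Why: MnO2 oxidises only the allylic alcohol and does so under neutral conditions without isomerising the E-C3=C4 bond.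

Step 21
Reactants: 25 methyl 2-(bromomethyl)acrylate
Product: 26 methyl 2-[(4,4,5,5-tetramethyl-1,3,2-dioxaborolan-2-yl)methyl]acrylate
Conditions: bis(pinacolato)diboron, CuCl (10 mol %), KOAc, DMF, rt
Reagents that add atoms: bis(pinacolato)diboron, CC1(C)OB(OC1(C)C)B1OC(C)(C)C(C)(C)O1
Why: Copper-catalysed allylic borylation (Hosomi–Miyaura type); SN2 and SN2′ attack of the boryl copper species give the same product from this symmetrical allyl system.

Step 22
Reactants: 24 (E)-enal; 26 methyl 2-[(4,4,5,5-tetramethyl-1,3,2-dioxaborolan-2-yl)methyl]acrylate
Product: 27 allylboronate enal: as 24, with the terminal CH=CH2 converted into CH=C(CO2CH3)CH2B(pin), C14 cis to CH2B (2E by the sequence rule)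
Conditions: 26 (5 equiv), second-generation Hoveyda–Grubbs catalyst RuCl2(H2IMes)(=CH-C6H4-2-OiPr) (10 mol %), CH2Cl2, 40 °C
Reagents that add atoms: none
Why: Cross-metathesis of a terminal olefin with a 2-substituted acrylate, the slow partner that does not homodimerise and is therefore used in excess; thermodynamic control places C14 trans to the ester. The trisubstituted olefins and the peroxide are inert to the ruthenium carbene, and boronate and enal do not react with each other at 40 °C without acid.

Step 23
Reactants: 27 allylboronate enal
Product: 29 the target CNP0238885.7, via macrocyclic borate 28 (not isolated)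
Conditions: (R)-TRIP (3,3′-bis(2,4,6-triisopropylphenyl)-1,1′-binaphthyl-2,2′-diyl hydrogen phosphate, 20 mol %), 4 Å molecular sieves, toluene, 27 added by syringe pump to 0.002 M, rt to 40 °C; then PPTS, rt
Reagents that add atoms: none
Why: Proposed new method: a 2-alkoxycarbonylallyl pinacolboronate adds to an aldehyde through a closed chair transition state, and a phosphoric acid hydrogen-bonded to a boronate oxygen lowers that barrier without opening it, so the E-boronate (C14 cis to CH2B) should give the 1,2-syn borate 28, which lactonises to the cis-fused lactone; the closest known reactions are the intermolecular lactone-forming allylboration with these boronates, the phosphoric-acid-catalysed allyl- and crotylboration of aldehydes, and intramolecular allylborations closing five- to eight-membered rings. The (R)-acid is expected, by analogy with its sense on simple aldehydes, to direct the allyl group to the Re face of C2 (2S, hence 1S by the syn rule); the (S)-acid is equally available should the macrocycle's own preference prove mismatched.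

**Compound list**

1 | 4-iodotoluene | Cc1ccc(I)cc1 | starting material
2 | (1S,2S)-3-iodo-6-methylcyclohexa-3,5-diene-1,2-diol | CC1=CC=C(I)[C@@H](O)[C@H]1O | intermediate
3 | (1R,2S)-3-methylcyclohexa-3,5-diene-1,2-diol | CC1=CC=C[C@@H](O)[C@H]1O | intermediate
4 | (3aS,7aR)-2,2,4-trimethyl-3a,7a-dihydro-1,3-benzodioxole | CC1=CC=C[C@H]2OC(C)(C)O[C@@H]12 | intermediate
5 | acetonide of (1R,4S,7R,8S)-1-methyl-2,3-dioxabicyclo[2.2.2]oct-5-ene-7,8-diol | C[C@]12C=C[C@H](OO1)[C@H]3OC(C)(C)O[C@H]32 | intermediate
6 | acetonide of (1R,4S,7R,8S)-1-methyl-2,3-dioxabicyclo[2.2.2]octane-7,8-diol | C[C@]12CC[C@H](OO1)[C@H]3OC(C)(C)O[C@H]32 | intermediate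
7 | (1R,4S,7R,8S)-1-methyl-2,3-dioxabicyclo[2.2.2]octane-7,8-diol | C[C@]12CC[C@H](OO1)[C@@H](O)[C@H]2O | intermediate
8 | (3R,6S)-3-methyl-1,2-dioxane-3,6-dicarbaldehyde | O=C[C@@]1(C)CC[C@H](OO1)C=O | intermediate
9 | (3R,6S)-6-(1-hydroxyethyl)-3-methyl-1,2-dioxane-3-carbaldehyde (carbinol epimers) | O=C[C@@]1(C)CC[C@H](OO1)C(C)O | intermediate
10 | (3R,6S)-6-acetyl-3-methyl-1,2-dioxane-3-carbaldehyde | O=C[C@@]1(C)CC[C@H](OO1)C(C)=O | intermediate
11 | but-3-yn-1-ol | C#CCCO | starting material
12 | dimethylaluminium alkoxide of (E)-4-(dimethylalumanyl)-3-methylbut-3-en-1-ol (alkenylalane) | C[Al](C)OCC/C(C)=C/[Al](C)C | intermediate (not isolated)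
13 | ethyl (E)-5-hydroxy-3-methylpent-2-enoate | CCOC(=O)/C=C(\C)CCO | intermediate
14 | ethyl (E)-5-iodo-3-methylpent-2-enoate | CCOC(=O)/C=C(\C)CCI | intermediate
15 | (E)-5-iodo-3-methylpent-2-en-1-ol | OC/C=C(\C)CCI | intermediate
16 | tert-butyl{[(E)-5-iodo-3-methylpent-2-en-1-yl]oxy}dimethylsilane | CC(C)(C)[Si](C)(C)OC/C=C(\C)CCI | intermediate
17 | bis[(E)-5-(tert-butyldimethylsilyloxy)-3-methylpent-3-en-1-yl]zinc | CC(C)(C)[Si](C)(C)OC/C=C(\C)CC[Zn]CC/C(C)=C/CO[Si](C)(C)C(C)(C)C | intermediate (not isolated)
18 | keto alcohol (7S,8R,11S): C11-acetyl dioxane with the (3E)-C2–C7 chain, C2 as TBS ether, C7–OH | CC(C)(C)[Si](C)(C)OC/C=C(\C)CC[C@H](O)[C@@]1(C)CC[C@H](OO1)C(C)=O | intermediate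
19 | methyl (12E)-enoate (C14 = ester carbon), C7–OH, C2–OTBS | CC(C)(C)[Si](C)(C)OC/C=C(\C)CC[C@H](O)[C@@]1(C)CC[C@H](OO1)/C(C)=C/C(=O)OC | intermediate
20 | diol: C14–OH and C7–OH, C2–OTBS | CC(C)(C)[Si](C)(C)OC/C=C(\C)CC[C@H](O)[C@@]1(C)CC[C@H](OO1)/C(C)=C/CO | intermediate
21 | diacetate: C7–OAc and C14–OAc, C2–OTBS | CC(C)(C)[Si](C)(C)OC/C=C(\C)CC[C@H](OC(C)=O)[C@@]1(C)CC[C@H](OO1)/C(C)=C/COC(C)=O | intermediate
22 | skipped diene: allyl group on C13, C7–OAc, C2–OTBS | CC(C)(C)[Si](C)(C)OC/C=C(\C)CC[C@H](OC(C)=O)[C@@]1(C)CC[C@H](OO1)/C(C)=C/CC=C | intermediate
23 | allylic alcohol: as 22 with C2–OH | OC/C=C(\C)CC[C@H](OC(C)=O)[C@@]1(C)CC[C@H](OO1)/C(C)=C/CC=C | intermediate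
24 | (3E)-enal: as 23 with C2 as CHO | O=C/C=C(\C)CC[C@H](OC(C)=O)[C@@]1(C)CC[C@H](OO1)/C(C)=C/CC=C | intermediate
25 | methyl 2-(bromomethyl)acrylate | C=C(CBr)C(=O)OC | starting material
26 | methyl 2-[(4,4,5,5-tetramethyl-1,3,2-dioxaborolan-2-yl)methyl]acrylate | C=C(CB1OC(C)(C)C(C)(C)O1)C(=O)OC | intermediate
27 | allylboronate enal: C1=C15 with C14 cis to CH2B(pin), C2 aldehyde | O=C/C=C(\C)CC[C@H](OC(C)=O)[C@@]1(C)CC[C@H](OO1)/C(C)=C/C/C=C(\CB2OC(C)(C)C(C)(C)O2)C(=O)OC | intermediate
28 | macrocyclic (1S,2S) pinacol borate of the C2 alcohol with C15(=CH2)CO2CH3 on C1 | C=C(C(=O)OC)[C@H]1[C@@H](OB2OC(C)(C)C(C)(C)O2)/C=C(\C)CC[C@H](OC(C)=O)[C@@]3(C)CC[C@H](OO3)/C(C)=C/C1 | intermediate (not isolated)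
29 | CNP0238885.7 | C=C1C(=O)O[C@H]2/C=C(\C)CC[C@H](OC(C)=O)[C@@]3(C)CC[C@H](OO3)/C(C)=C/C[C@@H]12 | target

**Step count and risks**

Total: 23 steps. Longest linear sequence: 18 steps from 4-iodotoluene (steps 1–9, 14–20, 22, 23); steps 10–13 and 21 are side branches.

Least certain steps:

Step 23 (the step carrying the new-method label). The ring closure may be too slow at high dilution, so that oligomerisation or acid-induced ionisation at the allylic C2–O bond takes over, and the catalyst may fail to override the macrocycle's own facial preference. The fallback uses silicon in place of boron and known Lewis-acid chemistry. It sets out from enal 24: cross-metathesis with methyl 2-[(trimethylsilyl)methyl]acrylate gives the allylsilane F1. Intramolecular Hosomi–Sakurai addition (BF3·OEt2, CH2Cl2, −78 °C, high dilution) follows; this reaction is known for closing carbocycles fused to α-methylene lactones and is tolerated by 1,2-dioxanes at low temperature. It gives the macrocyclic hydroxy ester F2, whose lactonisation with PPTS returns to the route at 29.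

Step 4 (key step). The ene reaction at the allylic hydrogens and incomplete facial selection may erode the cycloaddition, and 5 may rearrange before it is reduced. The fallback changes the element of facial control. It sets out from diol 3, which is converted with TBSOTf and 2,6-lutidine into the bis-silyl ether F3, whose two bulky groups screen one face more completely. Photooxygenation gives the endoperoxide F4 and diimide the saturated compound F5, and HF·pyridine returns to the route at diol 7.

Step 8. Discrimination between the two aldehydes may be incomplete (double addition), and the α-peroxy aldehyde may epimerise or fragment at C11 before it reacts. The fallback avoids the dialdehyde. It sets out from diol 7: regioselective oxidation through the stannylene acetal (Bu2SnO, then NBS), which activates the less hindered C12 oxygen, gives the hydroxy ketone F6, in which the C11 hydrogen is at a bridgehead and cannot be lost by enolisation. MeMgBr with CeCl3 at −78 °C gives the tertiary alcohol F7, and NaIO4 cleavage returns to the route at keto aldehyde 10.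

Step 14. Addition to the hindered aldehyde on the quaternary C8 may be slow, catalyst control over C7 may be incomplete, and the Lewis-acidic medium may enolise the ketone. The fallback separates bond formation from stereocontrol. It sets out from hydroxy aldehyde 9: the Grignard reagent from 16, with CeCl3 at −78 °C, gives the diol F8 as a mixture at C7, and Dess–Martin oxidation gives the diketone F9. Wittig olefination as in step 15, which takes only the unhindered methyl ketone, gives the keto enoate F10. Corey–Bakshi–Shibata reduction with the (R)-oxazaborolidine and catecholborane (large group C8, small group C6) sets 7S and returns to the route at 19.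

Step 15. Slow deprotonation at C11 by the ylide during a sluggish olefination would destroy the peroxide (Kornblum–DeLaMare cleavage), and E/Z selectivity may be incomplete. The fallback avoids a prolonged reaction at the ketone. It sets out from 18: vinylmagnesium bromide with CeCl3 at −78 °C, a fast non-basic addition, gives the tertiary allylic alcohol F11, and acetylation of both hydroxyls (Ac2O, DMAP) gives F12. The [3,3] transposition of the tertiary allylic acetate catalysed by divalent palladium (PdCl2(MeCN)2, THF, rt) moves the acetate to C14 and forms C12=C13, with E expected to predominate. It returns to the route at diacetate 21 and also saves step 16.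

**Further compounds**

F1 | step 23 | allylsilane enal: as 27 with CH2Si(CH3)3 in place of CH2B(pin) | O=C/C=C(\C)CC[C@H](OC(C)=O)[C@@]1(C)CC[C@H](OO1)/C(C)=C/C/C=C(\C[Si](C)(C)C)C(=O)OC
F2 | step 23 | macrocyclic (1S,2S) hydroxy ester: C2–OH, C15(=CH2)CO2CH3 on C1 | C=C(C(=O)OC)[C@H]1[C@@H](O)/C=C(\C)CC[C@H](OC(C)=O)[C@@]2(C)CC[C@H](OO2)/C(C)=C/C1
F3 | step 4 | bis(tert-butyldimethylsilyl) ether of diol 3 | CC1=CC=C[C@@H](O[Si](C)(C)C(C)(C)C)[C@H]1O[Si](C)(C)C(C)(C)C
F4 | step 4 | bis-silyl ether of (1R,4S,7R,8S)-1-methyl-2,3-dioxabicyclo[2.2.2]oct-5-ene-7,8-diol | C[C@]12C=C[C@H](OO1)[C@@H](O[Si](C)(C)C(C)(C)C)[C@H]2O[Si](C)(C)C(C)(C)C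
F5 | step 4 | bis-silyl ether of diol 7 | C[C@]12CC[C@H](OO1)[C@@H](O[Si](C)(C)C(C)(C)C)[C@H]2O[Si](C)(C)C(C)(C)C
F6 | step 8 | (1R,4S,7S)-7-hydroxy-1-methyl-2,3-dioxabicyclo[2.2.2]octan-8-one (ketone at C12) | C[C@]12CC[C@H](OO1)C(=O)[C@H]2O
F7 | step 8 | 1,8-dimethyl-2,3-dioxabicyclo[2.2.2]octane-7,8-diol (methyl carbinol at C12) | C[C@]12CC[C@H](OO1)C(C)(O)[C@H]2O
F8 | step 14 | diol: C7 and C12 carbinols (epimers), C2–OTBS | CC(C)(C)[Si](C)(C)OC/C=C(\C)CCC(O)[C@@]1(C)CC[C@H](OO1)C(C)O
F9 | step 14 | diketone: C7 ketone and C12 methyl ketone | CC(C)(C)[Si](C)(C)OC/C=C(\C)CCC(=O)[C@@]1(C)CC[C@H](OO1)C(C)=O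
F10 | step 14 | keto enoate: C7 ketone, (12E)-enoate | CC(C)(C)[Si](C)(C)OC/C=C(\C)CCC(=O)[C@@]1(C)CC[C@H](OO1)/C(C)=C/C(=O)OC
F11 | step 15 | tertiary allylic alcohol: C12(CH3)(OH)CH=CH2, C7–OH | CC(C)(C)[Si](C)(C)OC/C=C(\C)CC[C@H](O)[C@@]1(C)CC[C@H](OO1)C(C)(O)C=C
F12 | step 15 | diacetate of F11 (tertiary allylic acetate and C7–OAc) | CC(C)(C)[Si](C)(C)OC/C=C(\C)CC[C@H](OC(C)=O)[C@@]1(C)CC[C@H](OO1)C(C)(OC(C)=O)C=C
A1 | alternative 1 | 14-membered C7 ketone with C8 exocyclic methylene, E-C3=C4, silyl ethers at C2 and C16, PMB ether at C11 | C=C(CO[Si](C)(C)C(C)(C)C)[C@H]1[C@@H](O[Si](C)(C)C(C)(C)C)/C=C(\C)CCC(=O)C(=C)CC[C@@H](OCc2ccc(OC)cc2)/C(C)=C/C1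
A2 | alternative 2 | 14-membered ring with Z-C9=C10 between the epoxide carbon C8 and the C11 carbinol, lactone complete | C[C@@]12O[C@H]1CC/C(C)=C/[C@@H]1OC(=O)C(=C)[C@@H]1C/C=C(C)/[C@H](O)/C=C\2
A3 | alternative 3 | 14-membered carbocycle with saturated cis-lactone, 7,8-epoxide and triethylsilyl ether at C11 | O=C1C[C@H]5[C@@H](O1)/C=C(\C)CC[C@@H]4O[C@@]4(C)CC[C@@H](O[Si](CC)(CC)CC)/C(C)=C/C5
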